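**Retrosynthetic overview**
1. Target 17 ⇐ 2,5-dimethoxyquinone 16 (selective hydrolysis of the methoxy group next to the side chain) ⇐ tetramethoxyarene 15 (oxidative demethylation).
2. 15 ⇐ aryllithium 14 (from 13) + (S,E)-allylic bromide 12; 12 ⇐ alkyne 9 by carboalumination/formaldehyde, which fixes the E-alkene.
3. Key step: 9 ⇐ racemic tertiary allylic alcohol 4 by enantioselective C–N bond formation with sulfonylhydrazide 5, then N2-extruding retro-ene that copies the C–N stereocentre into the ring C–H stereocentre and places the ring alkene.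
4. 4 ⇐ enone 1 + Grignard reagent from bromide 2.
5. No ring is built: the cyclohexene ring comes from 1 and the quinone ring from 13 (unveiled last).

Assumptions: the target is taken exactly as the SMILES gives it ((S) at the ring carbon, E side-chain alkene); the enantiomer of the acid catalyst that furnishes the needed (S) sense in step 2 is the one used.

**Step 1**
Reactants: 1 2,6,6-trimethylcyclohex-2-en-1-one; 2 (4-bromobut-1-yn-1-yl)trimethylsilane
Product: 4 racemic 2,6,6-trimethyl-1-[4-(trimethylsilyl)but-3-yn-1-yl]cyclohex-2-en-1-ol, via Grignard reagent 3 (not isolated)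
Conditions: 2, Mg, THF, 40 °C; CeCl3, THF, −78 °C; then 1, −78 → 0 °C; aq NH4Cl
Reagents that add atoms: none
Why: Organocerium (Imamoto-type) 1,2-addition of the Grignard-derived nucleophile to the hindered enone, which has no enolisable α-hydrogen, gives the tertiary allylic alcohol; it is made racemic on purpose because step 2 is enantioconvergent.

**Step 2**
Reactants: 4 racemic 2,6,6-trimethyl-1-[4-(trimethylsilyl)but-3-yn-1-yl]cyclohex-2-en-1-ol; 5 4-methylbenzenesulfonohydrazide
Product: 9 (6S)-6-(but-3-yn-1-yl)-1,5,5-trimethylcyclohex-1-ene, via allylic sulfonylhydrazide 6 (not isolated), via allylic diazene 7 (not isolated), via silylated alkyne 8 (not isolated)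
Conditions: 5 (1.5 equiv), imidodiphosphorimidate Brønsted acid (the enantiomer found in a screen to give (S)-6; two homochiral 3,3'-bis[3,5-bis(trifluoromethyl)phenyl]-BINOL phosphorus units bridged by NH, each P=N–SO2CF3; C74H33F30N3O8P2S2; 5 mol %), 5 Å MS, CHCl3, −40 °C; then K2CO3 (3 equiv), MeOH, −40 → 45 °C
Reagents that add atoms: none
Why: Proposed new method: the confined chiral acid ionises either enantiomer of 4 to one achiral cyclohexenyl cation paired with the chiral anion, the NH2 of 5 adds to the less hindered secondary allyl terminus (the other is tertiary and neopentyl) on the anion-controlled face to form the C–N bond and the (S) stereocentre of 6, base expels p-toluenesulfinate to give diazene 7, whose concerted six-membered retro-ene loss of N2 delivers hydrogen to the former carbinol carbon on the face that carried nitrogen, so the C–N stereocentre is copied into the (S) C–H stereocentre with the alkene fixed in the 2,3-position, and methanolysis removes the silyl group; the closest known reaction types are Brønsted-acid SN1-type allylic amination through chiral ion pairs (counteranion-directed catalysis) and the Myers/Kabalka allylic diazene reductive transposition, which have not been combined or run enantioconvergently on a tertiary cyclic allylic alcohol.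

**Step 3**
Reactants: 9 (6S)-6-(but-3-yn-1-yl)-1,5,5-trimethylcyclohex-1-ene
Product: 11 (2E)-3-methyl-5-[(1S)-2,6,6-trimethylcyclohex-2-en-1-yl]pent-2-en-1-ol, via alkenyldimethylalane 10 (not isolated)
Conditions: Me3Al (2.5 equiv), Cp2ZrCl2 (25 mol %), CH2Cl2, 0 °C → rt; n-BuLi, THF, −78 °C; (CH2O)n, −78 °C → rt
Reagents that add atoms: trimethylaluminium, C[Al](C)C; formaldehyde (as paraformaldehyde), C=O
Why: Negishi zirconium-catalysed carboalumination adds methyl and aluminium syn across the terminal alkyne with aluminium at the terminus (E ≥ 98:2), and the derived alanate is hydroxymethylated by formaldehyde with retention of geometry, leaving the ring alkene and the stereocentre untouched.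

**Step 4**
Reactants: 11 (2E)-3-methyl-5-[(1S)-2,6,6-trimethylcyclohex-2-en-1-yl]pent-2-en-1-ol
Product: 12 (6S)-6-[(3E)-5-bromo-3-methylpent-3-en-1-yl]-1,5,5-trimethylcyclohex-1-ene
Conditions: PBr3 (0.4 equiv), pyridine (cat.), Et2O, −10 °C
Reagents that add atoms: phosphorus tribromide, BrP(Br)Br
Why: SN2-type bromination of the primary allylic alcohol through its phosphite ester at low temperature proceeds without allylic transposition or loss of E geometry.

**Step 5**
Reactants: 12 (6S)-6-[(3E)-5-bromo-3-methylpent-3-en-1-yl]-1,5,5-trimethylcyclohex-1-ene; 13 1,2,4,5-tetramethoxybenzene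
Product: 15 1,2,4,5-tetramethoxy-3-{(2E)-3-methyl-5-[(1S)-2,6,6-trimethylcyclohex-2-en-1-yl]pent-2-en-1-yl}benzene, via aryllithium 14 (not isolated)
Conditions: 13, n-BuLi, THF, 0 °C → rt; CuBr·SMe2 (10 mol %), then 12, −78 → 0 °C
Reagents that add atoms: none
Why: Directed ortho-lithiation at the position flanked by two methoxy groups, then copper-catalysed SN2 allylation at the unhindered primary carbon (the γ-carbon is fully substituted), forms the aryl–CH2 bond with the E-alkene intact.

**Step 6**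
Reactants: 15 1,2,4,5-tetramethoxy-3-{(2E)-3-methyl-5-[(1S)-2,6,6-trimethylcyclohex-2-en-1-yl]pent-2-en-1-yl}benzene
Product: 16 2,5-dimethoxy-3-{(2E)-3-methyl-5-[(1S)-2,6,6-trimethylcyclohex-2-en-1-yl]pent-2-en-1-yl}cyclohexa-2,5-diene-1,4-dione
Conditions: (NH4)2Ce(NO3)6 (2.5 equiv), MeCN/H2O 3:1, 0 °C, 15 min
Reagents that add atoms: water, O
Why: Oxidative demethylation of a para-dimethoxyarene by (NH4)2Ce(NO3)6 (either para pair gives the same 2,5-dimethoxyquinone) is fast at 0 °C and spares isolated trisubstituted alkenes.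

**Step 7**
Reactants: 16 2,5-dimethoxy-3-{(2E)-3-methyl-5-[(1S)-2,6,6-trimethylcyclohex-2-en-1-yl]pent-2-en-1-yl}cyclohexa-2,5-diene-1,4-dione
Product: 17 2-hydroxy-5-methoxy-3-{(2E)-3-methyl-5-[(1S)-2,6,6-trimethylcyclohex-2-en-1-yl]pent-2-en-1-yl}cyclohexa-2,5-diene-1,4-dione
Conditions: 2 M aq KOH (3 equiv), MeOH/THF, 0 °C → rt; then cold 1 M HCl to pH 3
Reagents that add atoms: potassium hydroxide, [K+].[OH-]
Why: Vinylogous ester saponification (addition–elimination) is expected at the methoxy group flanked by the side chain, which is twisted out of conjugation and so more electrophilic, and the resulting hydroxyquinone anion resists a second substitution; the basic medium also protects the acid-sensitive alkenes.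

**Compound list**
1 | 2,6,6-trimethylcyclohex-2-en-1-one | CC1=CCCC(C)(C)C1=O | starting material
2 | (4-bromobut-1-yn-1-yl)trimethylsilane | C[Si](C)(C)C#CCCBr | starting material
3 | [4-(trimethylsilyl)but-3-yn-1-yl]magnesium bromide | C[Si](C)(C)C#CCC[Mg]Br | intermediate
4 | racemic 2,6,6-trimethyl-1-[4-(trimethylsilyl)but-3-yn-1-yl]cyclohex-2-en-1-ol | CC1=CCCC(C)(C)C1(O)CCC#C[Si](C)(C)C | intermediate
5 | 4-methylbenzenesulfonohydrazide | Cc1ccc(cc1)S(=O)(=O)NN | starting material
6 | N'-{(1S)-2,4,4-trimethyl-3-[4-(trimethylsilyl)but-3-yn-1-yl]cyclohex-2-en-1-yl}-4-methylbenzenesulfonohydrazide | C[Si](C)(C)C#CCCC1=C(C)[C@@H](NNS(=O)(=O)c2ccc(C)cc2)CCC1(C)C | intermediate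
7 | {(1S)-2,4,4-trimethyl-3-[4-(trimethylsilyl)but-3-yn-1-yl]cyclohex-2-en-1-yl}diazene | C[Si](C)(C)C#CCCC1=C(C)[C@@H](N=N)CCC1(C)C | intermediate
8 | trimethyl{4-[(1S)-2,6,6-trimethylcyclohex-2-en-1-yl]but-1-yn-1-yl}silane | C[Si](C)(C)C#CCC[C@@H]1C(C)=CCCC1(C)C | intermediate
9 | (6S)-6-(but-3-yn-1-yl)-1,5,5-trimethylcyclohex-1-ene | C#CCC[C@@H]1C(C)=CCCC1(C)C | intermediate
10 | dimethyl{(1E)-2-methyl-4-[(1S)-2,6,6-trimethylcyclohex-2-en-1-yl]but-1-en-1-yl}alumane | C[Al](C)/C=C(\C)CC[C@@H]1C(C)=CCCC1(C)C | intermediate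
11 | (2E)-3-methyl-5-[(1S)-2,6,6-trimethylcyclohex-2-en-1-yl]pent-2-en-1-ol | OC/C=C(\C)CC[C@@H]1C(C)=CCCC1(C)C | intermediate
12 | (6S)-6-[(3E)-5-bromo-3-methylpent-3-en-1-yl]-1,5,5-trimethylcyclohex-1-ene | BrC/C=C(\C)CC[C@@H]1C(C)=CCCC1(C)C | intermediate
13 | 1,2,4,5-tetramethoxybenzene | COc1cc(OC)c(OC)cc1OC | starting material
14 | (2,3,5,6-tetramethoxyphenyl)lithium | [Li]c1c(OC)c(OC)cc(OC)c1OC | intermediate
15 | 1,2,4,5-tetramethoxy-3-{(2E)-3-methyl-5-[(1S)-2,6,6-trimethylcyclohex-2-en-1-yl]pent-2-en-1-yl}benzene | COc1cc(OC)c(OC)c(C/C=C(\C)CC[C@@H]2C(C)=CCCC2(C)C)c1OC | intermediate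
16 | 2,5-dimethoxy-3-{(2E)-3-methyl-5-[(1S)-2,6,6-trimethylcyclohex-2-en-1-yl]pent-2-en-1-yl}cyclohexa-2,5-diene-1,4-dione | COC1=CC(=O)C(OC)=C(C/C=C(\C)CC[C@@H]2C(C)=CCCC2(C)C)C1=O | intermediate
17 | 2-hydroxy-5-methoxy-3-{(2E)-3-methyl-5-[(1S)-2,6,6-trimethylcyclohex-2-en-1-yl]pent-2-en-1-yl}cyclohexa-2,5-diene-1,4-dione | COC1=CC(=O)C(O)=C(C/C=C(\C)CC[C@@H]2C(C)=CCCC2(C)C)C1=O | target

**Totals and risks**
Total step count: 7. Longest linear sequence: 7 steps (1 → 4 → 9 → 11 → 12 → 15 → 16 → 17).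

The three steps most likely to fail are the proposed step 2, step 7 and step 5.

The proposed step 2 may give low enantioselectivity, attack at the tertiary terminus, or re-ionisation of 6 before the base is added. Its fallback uses known chemistry, sets out from 4 and comes back at 9. Alcohol 4 is oxidised with 1,3-transposition (Dauben type) by pyridinium chlorochromate (C5H5NH)[CrO3Cl] in CH2Cl2 to 2,4,4-trimethyl-3-[4-(trimethylsilyl)but-3-yn-1-yl]cyclohex-2-en-1-one F1. Reduction with (S)-2-methyl-CBS-oxazaborolidine and catecholborane in toluene at −78 °C gives (1R)-2,4,4-trimethyl-3-[4-(trimethylsilyl)but-3-yn-1-yl]cyclohex-2-en-1-ol F2. Myers reductive transposition (2-nitrobenzenesulfonohydrazide, PPh3, diethyl azodicarboxylate, THF, −30 °C → rt) inverts the carbinol carbon to N-{(1S)-2,4,4-trimethyl-3-[4-(trimethylsilyl)but-3-yn-1-yl]cyclohex-2-en-1-yl}-2-nitrobenzenesulfonohydrazide F3. F3 loses sulfinic acid to diazene 7 and then N2 to 8, and K2CO3/MeOH gives 9.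

In step 7 the hydroxide may attack the unhindered methoxy group instead, or both. The fallback fixes the hydroxyl position by construction, sets out from bromide 12 and comes back at 17. 2,4,5-Trimethoxyphenol F7 is converted with NaH in toluene into sodium 2,4,5-trimethoxyphenolate F8. F8 is C-allylated by 12 at its only free ortho position to give 3,4,6-trimethoxy-2-{(2E)-3-methyl-5-[(1S)-2,6,6-trimethylcyclohex-2-en-1-yl]pent-2-en-1-yl}phenol F9. Ac2O/pyridine gives the aryl acetate F10. (NH4)2Ce(NO3)6 in MeCN/H2O oxidises the para-dimethoxy pair and leaves the acetate, giving the 2-acetoxy-5-methoxyquinone F11. K2CO3/MeOH at 0 °C removes the acetate to give 17.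

In step 5 the aryllithium may give SN2′ attack, halogen–metal exchange or Wurtz coupling with the allylic bromide. The fallback moves the bond formation to the vinyl–CH2 bond, sets out from alkyne 9 (through alane 10) and aryllithium 14, and comes back at 15. Aryllithium 14 is quenched with DMF to give 2,3,5,6-tetramethoxybenzaldehyde F4. NaBH4 in MeOH gives (2,3,5,6-tetramethoxyphenyl)methanol F5. Concentrated HCl in CH2Cl2 at 0 °C gives 3-(chloromethyl)-1,2,4,5-tetramethoxybenzene F6. Alane 10, made from 9 as in step 3 without the formaldehyde quench, is coupled with F6 using Pd(PPh3)4 (5 mol %) in THF (Negishi-type alkenylalane–benzyl chloride coupling) to give 15 directly.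

**Further compounds**
F1 | step 2 | 2,4,4-trimethyl-3-[4-(trimethylsilyl)but-3-yn-1-yl]cyclohex-2-en-1-one | C[Si](C)(C)C#CCCC1=C(C)C(=O)CCC1(C)C
F2 | step 2 | (1R)-2,4,4-trimethyl-3-[4-(trimethylsilyl)but-3-yn-1-yl]cyclohex-2-en-1-ol | C[Si](C)(C)C#CCCC1=C(C)[C@H](O)CCC1(C)C
F3 | step 2 | N-{(1S)-2,4,4-trimethyl-3-[4-(trimethylsilyl)but-3-yn-1-yl]cyclohex-2-en-1-yl}-2-nitrobenzenesulfonohydrazide | C[Si](C)(C)C#CCCC1=C(C)[C@@H](N(N)S(=O)(=O)c2ccccc2[N+](=O)[O-])CCC1(C)C
F4 | step 5 | 2,3,5,6-tetramethoxybenzaldehyde | COc1cc(OC)c(OC)c(C=O)c1OC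
F5 | step 5 | (2,3,5,6-tetramethoxyphenyl)methanol | COc1cc(OC)c(OC)c(CO)c1OC
F6 | step 5 | 3-(chloromethyl)-1,2,4,5-tetramethoxybenzene | COc1cc(OC)c(OC)c(CCl)c1OC
F7 | step 7 | 2,4,5-trimethoxyphenol | Oc1cc(OC)c(OC)cc1OC
F8 | step 7 | sodium 2,4,5-trimethoxyphenolate | [Na+].[O-]c1cc(OC)c(OC)cc1OC
F9 | step 7 | 3,4,6-trimethoxy-2-{(2E)-3-methyl-5-[(1S)-2,6,6-trimethylcyclohex-2-en-1-yl]pent-2-en-1-yl}phenol | Oc1c(C/C=C(\C)CC[C@@H]2C(C)=CCCC2(C)C)c(OC)c(OC)cc1OC
F10 | step 7 | 3,4,6-trimethoxy-2-{(2E)-3-methyl-5-[(1S)-2,6,6-trimethylcyclohex-2-en-1-yl]pent-2-en-1-yl}phenyl acetate | CC(=O)Oc1c(C/C=C(\C)CC[C@@H]2C(C)=CCCC2(C)C)c(OC)c(OC)cc1OC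
F11 | step 7 | 4-methoxy-2-{(2E)-3-methyl-5-[(1S)-2,6,6-trimethylcyclohex-2-en-1-yl]pent-2-en-1-yl}-3,6-dioxocyclohexa-1,4-dien-1-yl acetate | COC1=CC(=O)C(OC(C)=O)=C(C/C=C(\C)CC[C@@H]2C(C)=CCCC2(C)C)C1=O
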